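**Retrosynthetic overview**
- The target is the caffeate of the C9 alcohol of a (2R,3S,4S)-2-aryl-4-benzyl-oxolane. The last disconnections are the C9–O acyl bond (carbodiimide esterification with silyl-protected caffeic acid) and the four phenol silyl ethers.
- C9–OH comes from a C3 methyl ester. The C4 benzyl group (3,4-cis) comes from hydrogenation of a 4-(Z)-arylmethylidene. The C3–H (2,3-trans) comes from Krapcho loss of one ester of a 3,3-diester.
- The strategy rests on the oxolane ring O1–C2–C3–C4–C5 with the aryl group on C2, the branch C9 on C3 and the benzylic carbon C7′ on C4. It is cut into O1–C5–C4–C7′ (propargyl alcohol), C2–C3–C9 with the C2 aryl group (arylidene malonate) and the aryl ring on C7′ (aryl iodide).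
- Bonds O1–C2, C3–C4 and C7′–aryl are made in one palladium-mediated operation, which closes the only ring built in the route and sets C2.
- The guaiacyl phenols are carried as benzyl ethers through the basic cascade and the Krapcho step (aryl silyl ethers would not survive lithium alkoxide in DMSO or chloride in wet DMSO at 140 °C). They are lost in the hydrogenation and replaced by TBS for the endgame.

Key step: step 3

Remark on numbering: O1, C2 (aryl-bearing), C3, C4, C5 are the oxolane atoms; C9 is the carbon on C3 and C7′ the benzylic carbon on C4.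
Assumptions: 4-(benzyloxy)-3-methoxybenzaldehyde is bought. The hand of the bisphosphine that gives (2S)-9 cannot be predicted, so the DTBM-SEGPHOS enantiomer for step 3 is chosen after a first run.

**Route**

Step 1
Reactants: 1 4-(benzyloxy)-3-methoxybenzaldehyde; 2 dimethyl malonate
Product: 3 dimethyl 2-{[4-(benzyloxy)-3-methoxyphenyl]methylidene}propanedioate
Conditions: piperidine (0.1 equiv), AcOH (0.1 equiv), toluene, reflux, Dean–Stark
Reagents that add atoms: none
Why: Knoevenagel condensation driven by azeotropic removal of water; the two ester groups are identical, so no alkene geometry arises.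

Step 2
Reactants: 4 4-iodo-2-methoxyphenol
Product: 5 1-(benzyloxy)-4-iodo-2-methoxybenzene
Conditions: BnBr (1.1 equiv), K2CO3, DMF, rt
Reagents that add atoms: benzyl bromide, BrCc1ccccc1
Why: Williamson ether synthesis on the phenoxide; the benzyl ether is inert to the alkoxide/DMSO medium of step 3 and to hot chloride in step 4.

Step 3
Reactants: 6 prop-2-yn-1-ol; 3 dimethyl 2-{[4-(benzyloxy)-3-methoxyphenyl]methylidene}propanedioate; 5 1-(benzyloxy)-4-iodo-2-methoxybenzene
Product: 9 dimethyl (2S,4Z)-2-[4-(benzyloxy)-3-methoxyphenyl]-4-{[4-(benzyloxy)-3-methoxyphenyl]methylidene}oxolane-3,3-dicarboxylate, via lithium prop-2-yn-1-olate 7 (not isolated), via lithium enolate of the oxa-Michael adduct 8 (not isolated)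
Conditions: 6 (1.2 equiv), n-BuLi (1.1 equiv), THF, 0 °C; 3 (1.1 equiv), 0 °C to rt; then 5 (1.0 equiv), Pd2(dba)3 (2.5 mol%), the appropriate enantiomer of DTBM-SEGPHOS (6 mol%), THF/DMSO 1:1, rt
Reagents that add atoms: none
Why: Proposed new method: the alkoxide 7 adds reversibly to the arylidene malonate 3 (oxa-Michael, O1–C2) to give the stabilised malonate anion 8 as a rapidly interconverting pair of enantiomers, while zerovalent palladium bearing the chiral bisphosphine inserts into the C–I bond of 5; the divalent arylpalladium iodide binds the alkyne of 8, the malonate carbon attacks the internal alkyne carbon from the side away from palladium (C3–C4), and reductive elimination joins C7′ to the aryl group where palladium stood. The closest known reaction type is the racemic PdCl2(PPh3)2-mediated three-component coupling of propargyl alkoxides, alkylidene malonates and aryl halides to 4-arylmethylidene oxolanes; no enantioselective version is on record. The oxolane closes in the 5-exo-dig mode, fixed by the O–CH2 tether, which brings only the internal alkyne carbon within reach of C3. C2 is the only new stereocentre and is to be selected by the chiral bisphosphine on palladium in the irreversible cyclisation, the two enantiomers of 8 being replenished from each other by retro-oxa-Michael/re-addition (dynamic kinetic resolution), which is the unproven point. The step needs racemisation of 8 to be faster than ring closure, which the electron-rich aryl group (a loosened O1–C2 bond) and the low palladium loading favour, and it needs anti rather than syn carbopalladation, which the soft malonate nucleophile secures and which gives the Z alkene (aryl trans to C3).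

Step 4
Reactants: 9 dimethyl (2S,4Z)-2-[4-(benzyloxy)-3-methoxyphenyl]-4-{[4-(benzyloxy)-3-methoxyphenyl]methylidene}oxolane-3,3-dicarboxylate
Product: 10 methyl (2R,3R,4Z)-2-[4-(benzyloxy)-3-methoxyphenyl]-4-{[4-(benzyloxy)-3-methoxyphenyl]methylidene}oxolane-3-carboxylate
Conditions: LiCl (3 equiv), H2O (2 equiv), DMSO, 140 °C
Reagents that add atoms: none
Why: Krapcho dealkoxycarbonylation (chloride attack on one ester methyl group, loss of CO2, protonation of the ester dienolate at C3); the remaining C3–H is acidic (ester α and allylic), so C3 should settle with the ester trans to the C2 aryl group (3R), C2 is untouched (the change of its descriptor from S to R is only a change of priorities), and the alkene should stay exocyclic in conjugation with the electron-rich arene.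

Step 5
Reactants: 10 methyl (2R,3R,4Z)-2-[4-(benzyloxy)-3-methoxyphenyl]-4-{[4-(benzyloxy)-3-methoxyphenyl]methylidene}oxolane-3-carboxylate
Product: 11 methyl (2R,3R,4S)-2-(4-hydroxy-3-methoxyphenyl)-4-[(4-hydroxy-3-methoxyphenyl)methyl]oxolane-3-carboxylate
Conditions: H2 (1 atm), Pd/C (10% palladium on carbon), EtOAc, rt, stopped after uptake of 3 equiv
Reagents that add atoms: none
Why: heterogeneous catalytic hydrogenation with concurrent hydrogenolysis of both benzyl ethers; hydrogen should reach C4=C7′ from the face opposite the adjacent C3 ester (the C2 aryl group on the other face is one atom further away), which places the benzyl group cis to the ester (4S), and the neutral solvent and limited uptake are meant to spare the benzylic C2–O1 bond.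

Step 6
Reactants: 11 methyl (2R,3R,4S)-2-(4-hydroxy-3-methoxyphenyl)-4-[(4-hydroxy-3-methoxyphenyl)methyl]oxolane-3-carboxylate
Product: 12 methyl (2R,3R,4S)-2-[4-(tert-butyldimethylsilyloxy)-3-methoxyphenyl]-4-{[4-(tert-butyldimethylsilyloxy)-3-methoxyphenyl]methyl}oxolane-3-carboxylate
Conditions: TBSCl (2.5 equiv), imidazole (5 equiv), DMF, rt
Reagents that add atoms: tert-butyldimethylsilyl chloride, CC(C)(C)[Si](C)(C)Cl
Why: imidazole-promoted silylation of both phenols, too mild to epimerise C3; silyl ethers are chosen so that the final unmasking needs neither acid nor hydrogen.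

Step 7
Reactants: 12 methyl (2R,3R,4S)-2-[4-(tert-butyldimethylsilyloxy)-3-methoxyphenyl]-4-{[4-(tert-butyldimethylsilyloxy)-3-methoxyphenyl]methyl}oxolane-3-carboxylate
Product: 13 [(2R,3S,4S)-2-[4-(tert-butyldimethylsilyloxy)-3-methoxyphenyl]-4-{[4-(tert-butyldimethylsilyloxy)-3-methoxyphenyl]methyl}oxolan-3-yl]methanol
Conditions: i-Bu2AlH (DIBAL-H, 2.5 equiv), CH2Cl2, −78 °C to 0 °C; aq. potassium sodium tartrate
Reagents that add atoms: none
Why: hydride reduction of the ester to the primary alcohol C9–OH with a non-basic reagent at low temperature, which should keep C3 and the aryl silyl ethers intact (the descriptor of C3 changes from R to S by priority only).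

Step 8
Reactants: 14 caffeic acid
Product: 16 (E)-3-[3,4-bis(tert-butyldimethylsilyloxy)phenyl]prop-2-enoic acid, via tert-butyldimethylsilyl ester of bis-silylated caffeic acid 15 (not isolated)
Conditions: TBSCl (3.5 equiv), imidazole (7 equiv), DMF, rt; then AcOH/THF/H2O, rt
Reagents that add atoms: tert-butyldimethylsilyl chloride, CC(C)(C)[Si](C)(C)Cl
Why: exhaustive silylation followed by selective hydrolysis of the silyl ester, which is far more labile to aqueous acid than the two aryl silyl ethers.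

Step 9
Reactants: 13 [(2R,3S,4S)-2-[4-(tert-butyldimethylsilyloxy)-3-methoxyphenyl]-4-{[4-(tert-butyldimethylsilyloxy)-3-methoxyphenyl]methyl}oxolan-3-yl]methanol; 16 (E)-3-[3,4-bis(tert-butyldimethylsilyloxy)phenyl]prop-2-enoic acid
Product: 17 [(2R,3S,4S)-2-[4-(tert-butyldimethylsilyloxy)-3-methoxyphenyl]-4-{[4-(tert-butyldimethylsilyloxy)-3-methoxyphenyl]methyl}oxolan-3-yl]methyl (E)-3-[3,4-bis(tert-butyldimethylsilyloxy)phenyl]prop-2-enoate
Conditions: EDC·HCl (1.5 equiv), DMAP (0.2 equiv), CH2Cl2, 0 °C to rt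
Reagents that add atoms: none
Why: Steglich esterification of the only free hydroxyl group, a primary alcohol, with all phenols masked so that no aryl ester can form.

Step 10
Reactants: 17 [(2R,3S,4S)-2-[4-(tert-butyldimethylsilyloxy)-3-methoxyphenyl]-4-{[4-(tert-butyldimethylsilyloxy)-3-methoxyphenyl]methyl}oxolan-3-yl]methyl (E)-3-[3,4-bis(tert-butyldimethylsilyloxy)phenyl]prop-2-enoate
Product: 18 [(2R,3S,4S)-2-(4-hydroxy-3-methoxyphenyl)-4-[(4-hydroxy-3-methoxyphenyl)methyl]oxolan-3-yl]methyl (E)-3-(3,4-dihydroxyphenyl)prop-2-enoate (CNP0132883.1)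
Conditions: Bu4NF (TBAF, 4.4 equiv), AcOH (5 equiv), THF, 0 °C
Reagents that add atoms: none
Why: fluoride-mediated cleavage of the four aryl silyl ethers, fast at 0 °C because phenoxides are good leaving groups on silicon; the acetic acid buffer should protect the caffeate ester and the catechol from base and is too weak to ionise the benzylic C2–O1 bond.

**Compound list**
1 | 4-(benzyloxy)-3-methoxybenzaldehyde | COc1cc(C=O)ccc1OCc1ccccc1 | starting material
2 | dimethyl malonate | COC(=O)CC(=O)OC | starting material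
3 | dimethyl 2-{[4-(benzyloxy)-3-methoxyphenyl]methylidene}propanedioate | COC(=O)C(=Cc1ccc(OCc2ccccc2)c(OC)c1)C(=O)OC | intermediate
4 | 4-iodo-2-methoxyphenol | COc1cc(I)ccc1O | starting material
5 | 1-(benzyloxy)-4-iodo-2-methoxybenzene | COc1cc(I)ccc1OCc1ccccc1 | intermediate
6 | prop-2-yn-1-ol | C#CCO | starting material
7 | lithium prop-2-yn-1-olate | [Li+].[O-]CC#C | intermediate (not isolated)
8 | lithium enolate of dimethyl 2-{[4-(benzyloxy)-3-methoxyphenyl](prop-2-yn-1-yloxy)methyl}propanedioate, both enantiomers in equilibrium | [Li+].COC(=O)C(=C([O-])OC)C(OCC#C)c1ccc(OCc2ccccc2)c(OC)c1 | intermediate (not isolated)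
9 | dimethyl (2S,4Z)-2-[4-(benzyloxy)-3-methoxyphenyl]-4-{[4-(benzyloxy)-3-methoxyphenyl]methylidene}oxolane-3,3-dicarboxylate | COc1cc(/C=C2\CO[C@@H](c3ccc(OCc4ccccc4)c(OC)c3)C2(C(=O)OC)C(=O)OC)ccc1OCc1ccccc1 | intermediate
10 | methyl (2R,3R,4Z)-2-[4-(benzyloxy)-3-methoxyphenyl]-4-{[4-(benzyloxy)-3-methoxyphenyl]methylidene}oxolane-3-carboxylate | COc1cc(/C=C2\CO[C@@H](c3ccc(OCc4ccccc4)c(OC)c3)[C@@H]2C(=O)OC)ccc1OCc1ccccc1 | intermediate
11 | methyl (2R,3R,4S)-2-(4-hydroxy-3-methoxyphenyl)-4-[(4-hydroxy-3-methoxyphenyl)methyl]oxolane-3-carboxylate | COc1cc(C[C@@H]2CO[C@@H](c3ccc(O)c(OC)c3)[C@@H]2C(=O)OC)ccc1O | intermediate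
12 | methyl (2R,3R,4S)-2-[4-(tert-butyldimethylsilyloxy)-3-methoxyphenyl]-4-{[4-(tert-butyldimethylsilyloxy)-3-methoxyphenyl]methyl}oxolane-3-carboxylate | COc1cc(C[C@@H]2CO[C@@H](c3ccc(O[Si](C)(C)C(C)(C)C)c(OC)c3)[C@@H]2C(=O)OC)ccc1O[Si](C)(C)C(C)(C)C | intermediate
13 | [(2R,3S,4S)-2-[4-(tert-butyldimethylsilyloxy)-3-methoxyphenyl]-4-{[4-(tert-butyldimethylsilyloxy)-3-methoxyphenyl]methyl}oxolan-3-yl]methanol | COc1cc(C[C@@H]2CO[C@@H](c3ccc(O[Si](C)(C)C(C)(C)C)c(OC)c3)[C@@H]2CO)ccc1O[Si](C)(C)C(C)(C)C | intermediate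
14 | caffeic acid | OC(=O)/C=C/c1ccc(O)c(O)c1 | starting material
15 | tert-butyldimethylsilyl (E)-3-[3,4-bis(tert-butyldimethylsilyloxy)phenyl]prop-2-enoate | CC(C)(C)[Si](C)(C)OC(=O)/C=C/c1ccc(O[Si](C)(C)C(C)(C)C)c(O[Si](C)(C)C(C)(C)C)c1 | intermediate (not isolated)
16 | (E)-3-[3,4-bis(tert-butyldimethylsilyloxy)phenyl]prop-2-enoic acid | OC(=O)/C=C/c1ccc(O[Si](C)(C)C(C)(C)C)c(O[Si](C)(C)C(C)(C)C)c1 | intermediate
17 | [(2R,3S,4S)-2-[4-(tert-butyldimethylsilyloxy)-3-methoxyphenyl]-4-{[4-(tert-butyldimethylsilyloxy)-3-methoxyphenyl]methyl}oxolan-3-yl]methyl (E)-3-[3,4-bis(tert-butyldimethylsilyloxy)phenyl]prop-2-enoate | COc1cc(C[C@@H]2CO[C@@H](c3ccc(O[Si](C)(C)C(C)(C)C)c(OC)c3)[C@@H]2COC(=O)/C=C/c2ccc(O[Si](C)(C)C(C)(C)C)c(O[Si](C)(C)C(C)(C)C)c2)ccc1O[Si](C)(C)C(C)(C)C | intermediate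
18 | [(2R,3S,4S)-2-(4-hydroxy-3-methoxyphenyl)-4-[(4-hydroxy-3-methoxyphenyl)methyl]oxolan-3-yl]methyl (E)-3-(3,4-dihydroxyphenyl)prop-2-enoate | COc1cc(C[C@@H]2CO[C@@H](c3ccc(O)c(OC)c3)[C@@H]2COC(=O)/C=C/c2ccc(O)c(O)c2)ccc1O | target

**Step count**
Total: 10 steps. Longest linear sequence: 8 steps (1, 3, 4, 5, 6, 7, 9, 10); steps 2 and 8 are side branches.

**Steps most likely to fail**

1. Step 3. The chiral palladium species may discriminate poorly between the two equilibrating enantiomers of 8, or ring closure may outrun their interconversion, so that 9 forms with low enantiomeric purity.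
Fallback (from 3, 5 and 6, back at 10): the coupling is run in its known racemic form with PdCl2(PPh3)2 reduced to zerovalent palladium by n-BuLi in THF/DMSO at rt. This gives racemic dimethyl (4Z)-2-[4-(benzyloxy)-3-methoxyphenyl]-4-{[4-(benzyloxy)-3-methoxyphenyl]methylidene}oxolane-3,3-dicarboxylate F1. Krapcho treatment as in step 4 gives the racemic trans ester, methyl (2R*,3R*,4Z)-2-[4-(benzyloxy)-3-methoxyphenyl]-4-{[4-(benzyloxy)-3-methoxyphenyl]methylidene}oxolane-3-carboxylate F2. LiOH in THF/H2O gives the racemic trans acid, (2R*,3R*,4Z)-2-[4-(benzyloxy)-3-methoxyphenyl]-4-{[4-(benzyloxy)-3-methoxyphenyl]methylidene}oxolane-3-carboxylic acid F3. Crystallisation with enantiopure 1-phenylethylamine is to give the diastereomerically pure salt, 1-phenylethylammonium (2R,3R,4Z)-2-[4-(benzyloxy)-3-methoxyphenyl]-4-{[4-(benzyloxy)-3-methoxyphenyl]methylidene}oxolane-3-carboxylate F4; the amine is taken as the enantiomer whose salt with the (2R,3R) acid proves the less soluble. Aqueous KHSO4 frees the (2R,3R,4Z)-2-[4-(benzyloxy)-3-methoxyphenyl]-4-{[4-(benzyloxy)-3-methoxyphenyl]methylidene}oxolane-3-carboxylic acid F5, and MeI/K2CO3 in DMF gives 10.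

2. Step 4. Under hot chloride in wet DMSO the exocyclic C4=C7′ bond may migrate into the ring (to the C3=C4 enoate), which would erase C3 and change the face offered in step 5; the C3 epimer ratio may also be unfavourable.
Fallback (from 9, back at 10): mono-saponification with KOH (1.05 equiv) in MeOH/THF/H2O at rt gives the malonic half acid, (2S,4Z)-2-[4-(benzyloxy)-3-methoxyphenyl]-4-{[4-(benzyloxy)-3-methoxyphenyl]methylidene}-3-(methoxycarbonyl)oxolane-3-carboxylic acid F6, as both C3 epimers. Decarboxylation in toluene at 100 °C under neutral conditions, through the ester enol and not a free dienolate, should give 10 together with its C3 epimer, methyl (2R,3S,4Z)-2-[4-(benzyloxy)-3-methoxyphenyl]-4-{[4-(benzyloxy)-3-methoxyphenyl]methylidene}oxolane-3-carboxylate F7. Catalytic NaOMe in MeOH at 0 °C converts F7 into the trans ester 10.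

3. Step 5. Hydrogen delivery to C4=C7′ may be poorly face-selective on the ester, the alkene may migrate on palladium before it is reduced, or the benzylic C2–O1 bond may be hydrogenolysed once the para phenol is free.
Fallback (from 10, back at 13): the ester is reduced first with i-Bu2AlH in CH2Cl2 at −78 °C to the homoallylic alcohol, [(2R,3S,4Z)-2-[4-(benzyloxy)-3-methoxyphenyl]-4-{[4-(benzyloxy)-3-methoxyphenyl]methylidene}oxolan-3-yl]methanol F8. Hydrogenation over Pd/C in EtOAc, a substrate class (3-hydroxymethyl-4-arylmethylidene-2-aryloxolanes) for which the 3,4-cis outcome has precedent, with loss of both benzyl groups, should give the triol 4-[(2R,3S,4S)-4-[(4-hydroxy-3-methoxyphenyl)methyl]-3-(hydroxymethyl)oxolan-2-yl]-2-methoxyphenol F9. TBSCl/imidazole in DMF gives the tris silyl ether, tert-butyl{[(2R,3S,4S)-2-[4-(tert-butyldimethylsilyloxy)-3-methoxyphenyl]-4-{[4-(tert-butyldimethylsilyloxy)-3-methoxyphenyl]methyl}oxolan-3-yl]methoxy}dimethylsilane F10. PPTS in MeOH at rt cleaves only the primary alkyl silyl ether and gives 13.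

**Further compounds**
F1 | step 3 | racemic dimethyl (4Z)-2-[4-(benzyloxy)-3-methoxyphenyl]-4-{[4-(benzyloxy)-3-methoxyphenyl]methylidene}oxolane-3,3-dicarboxylate | COc1cc(/C=C2\COC(c3ccc(OCc4ccccc4)c(OC)c3)C2(C(=O)OC)C(=O)OC)ccc1OCc1ccccc1
F2 | step 3 | racemic methyl (2R*,3R*,4Z)-2-[4-(benzyloxy)-3-methoxyphenyl]-4-{[4-(benzyloxy)-3-methoxyphenyl]methylidene}oxolane-3-carboxylate (both enantiomers written) | COc1cc(/C=C2\CO[C@@H](c3ccc(OCc4ccccc4)c(OC)c3)[C@@H]2C(=O)OC)ccc1OCc1ccccc1.COc1cc(/C=C2\CO[C@H](c3ccc(OCc4ccccc4)c(OC)c3)[C@H]2C(=O)OC)ccc1OCc1ccccc1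
F3 | step 3 | racemic (2R*,3R*,4Z)-2-[4-(benzyloxy)-3-methoxyphenyl]-4-{[4-(benzyloxy)-3-methoxyphenyl]methylidene}oxolane-3-carboxylic acid (both enantiomers written) | COc1cc(/C=C2\CO[C@@H](c3ccc(OCc4ccccc4)c(OC)c3)[C@@H]2C(=O)O)ccc1OCc1ccccc1.COc1cc(/C=C2\CO[C@H](c3ccc(OCc4ccccc4)c(OC)c3)[C@H]2C(=O)O)ccc1OCc1ccccc1
F4 | step 3 | 1-phenylethylammonium (2R,3R,4Z)-2-[4-(benzyloxy)-3-methoxyphenyl]-4-{[4-(benzyloxy)-3-methoxyphenyl]methylidene}oxolane-3-carboxylate (one amine enantiomer, its stereocentre left unspecified in the SMILES) | CC([NH3+])c1ccccc1.COc1cc(/C=C2\CO[C@@H](c3ccc(OCc4ccccc4)c(OC)c3)[C@@H]2C(=O)[O-])ccc1OCc1ccccc1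
F5 | step 3 | (2R,3R,4Z)-2-[4-(benzyloxy)-3-methoxyphenyl]-4-{[4-(benzyloxy)-3-methoxyphenyl]methylidene}oxolane-3-carboxylic acid | COc1cc(/C=C2\CO[C@@H](c3ccc(OCc4ccccc4)c(OC)c3)[C@@H]2C(=O)O)ccc1OCc1ccccc1
F6 | step 4 | (2S,4Z)-2-[4-(benzyloxy)-3-methoxyphenyl]-4-{[4-(benzyloxy)-3-methoxyphenyl]methylidene}-3-(methoxycarbonyl)oxolane-3-carboxylic acid (both C3 epimers) | COc1cc(/C=C2\CO[C@@H](c3ccc(OCc4ccccc4)c(OC)c3)C2(C(=O)O)C(=O)OC)ccc1OCc1ccccc1
F7 | step 4 | methyl (2R,3S,4Z)-2-[4-(benzyloxy)-3-methoxyphenyl]-4-{[4-(benzyloxy)-3-methoxyphenyl]methylidene}oxolane-3-carboxylate | COc1cc(/C=C2\CO[C@@H](c3ccc(OCc4ccccc4)c(OC)c3)[C@H]2C(=O)OC)ccc1OCc1ccccc1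
F8 | step 5 | [(2R,3S,4Z)-2-[4-(benzyloxy)-3-methoxyphenyl]-4-{[4-(benzyloxy)-3-methoxyphenyl]methylidene}oxolan-3-yl]methanol | COc1cc(/C=C2\CO[C@@H](c3ccc(OCc4ccccc4)c(OC)c3)[C@@H]2CO)ccc1OCc1ccccc1
F9 | step 5 | 4-[(2R,3S,4S)-4-[(4-hydroxy-3-methoxyphenyl)methyl]-3-(hydroxymethyl)oxolan-2-yl]-2-methoxyphenol | COc1cc(C[C@@H]2CO[C@@H](c3ccc(O)c(OC)c3)[C@@H]2CO)ccc1O
F10 | step 5 | tert-butyl{[(2R,3S,4S)-2-[4-(tert-butyldimethylsilyloxy)-3-methoxyphenyl]-4-{[4-(tert-butyldimethylsilyloxy)-3-methoxyphenyl]methyl}oxolan-3-yl]methoxy}dimethylsilane | COc1cc(C[C@@H]2CO[C@@H](c3ccc(O[Si](C)(C)C(C)(C)C)c(OC)c3)[C@@H]2CO[Si](C)(C)C(C)(C)C)ccc1O[Si](C)(C)C(C)(C)C
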